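The ring (numbered as cyclohex-4-ene-1,3-dione) is cut at C2–C3 and C1–C6. This exposes C1(=O)–C2(prenyl)2 as diprenylketene and C3–C6 as an aromatic furan: the furan C2–O, 3-acyl group, C4–O, ring oxygen and 5-prenyl group map onto the C3 carbonyl, C4 acyl group, C5 enol, C6 hydroxyl and C6 prenyl group. In the key step a 3-acyl-5-prenyl-2,4-bis(silyloxy)furan, made from a 3-acyltetronic acid, is dearomatized by a formal [4+2] annulation with the ketene under chiral ammonium catalysis; the first C–C bond sets C6, and collapse of the oxygen bridge turns the furan oxygen into the tertiary hydroxyl.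

Key step: step 8

Remark: 6 and 15 are each written as one enol tautomer; 7 is written as the 2,4-bis(silyloxy)furan, and any O-silyl positional isomer would give the same furanolate on activation. The sense of induction of the ammonium catalyst cannot be predicted with confidence, so the cinchonidinium salt or its pseudoenantiomeric cinchoninium salt is taken, whichever delivers the (6S) product.

Step 1
Reactants: 1 methyl oxirane-2-carboxylate (racemic methyl glycidate); 2 (2-methylprop-1-en-1-yl)magnesium bromide
Product: 3 methyl 2-hydroxy-5-methylhex-4-enoate (racemic)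
Conditions: CuI (10 mol%), THF, −78 to −40 °C; then sat. aq. NH4Cl
Reagents that add atoms: none
Why: Copper-catalysed Grignard opening of the glycidic ester by SN2 attack at the unsubstituted epoxide carbon is faster than addition to the ester and turns the alkenyl group plus the epoxide CH2 into the prenyl side chain; the racemate suffices because this centre is erased in step 4.

Step 2
Reactants: 3 methyl 2-hydroxy-5-methylhex-4-enoate; 4 methyl 4-methyl-3-oxopentanoate
Product: 5 methyl 5-methyl-2-[(4-methyl-3-oxopentanoyl)oxy]hex-4-enoate
Conditions: DMAP (20 mol%), toluene, reflux, 4 Å molecular sieves (MeOH removal)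
Reagents that add atoms: none
Why: DMAP-catalysed transesterification of the β-keto ester (through its acylketene) acylates the secondary hydroxyl, and removal of methanol drives the equilibrium.

Step 3
Reactants: 5 methyl 5-methyl-2-[(4-methyl-3-oxopentanoyl)oxy]hex-4-enoate
Product: 6 4-hydroxy-5-(3-methylbut-2-en-1-yl)-3-(2-methylpropanoyl)furan-2(5H)-one (racemic)
Conditions: KOtBu (2.2 equiv), THF, 0 °C to rt; then 1 M HCl
Reagents that add atoms: none
Why: Lacey–Dieckmann cyclisation, in which the enolate of the doubly activated methylene attacks the methyl ester to close the five-membered ring and the strongly acidic 3-acyltetronate formed drives the condensation.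

Step 4
Reactants: 6 4-hydroxy-5-(3-methylbut-2-en-1-yl)-3-(2-methylpropanoyl)furan-2(5H)-one
Product: 7 2-methyl-1-[5-(3-methylbut-2-en-1-yl)-2,4-bis(trimethylsilyloxy)furan-3-yl]propan-1-one
Conditions: TMSOTf (2.3 equiv), Et3N (3 equiv), Et2O, 0 °C; pentane, decant from the ammonium salt, concentrate under Ar, use at once
Reagents that add atoms: trimethylsilyl trifluoromethanesulfonate, C[Si](C)(C)OS(=O)(=O)C(F)(F)F
Why: O-silylation of the acidic enol followed by silyl triflate/amine soft enolisation at C5, whose proton is vinylogously activated by the lactone and acyl carbonyls, is the usual conversion of a butenolide into an aromatic 2-silyloxyfuran; the C5 stereocentre is erased here.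

Step 5
Reactants: 8 2,2-dimethyl-1,3-dioxane-4,6-dione (Meldrum's acid); 9 1-bromo-3-methylbut-2-ene (prenyl bromide)
Product: 10 2,2-dimethyl-5,5-bis(3-methylbut-2-en-1-yl)-1,3-dioxane-4,6-dione
Conditions: 9 (2.2 equiv), K2CO3, DMF, rt
Reagents that add atoms: none
Why: Double C-alkylation of the highly acidic cyclic malonate by the allylic bromide under mild carbonate conditions.

Step 6
Reactants: 10 2,2-dimethyl-5,5-bis(3-methylbut-2-en-1-yl)-1,3-dioxane-4,6-dione
Product: 11 5-methyl-2-(3-methylbut-2-en-1-yl)hex-4-enoic acid
Conditions: pyridine/H2O (10:1), reflux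
Reagents that add atoms: water, O
Why: Hydrolytic opening of the acylal and decarboxylation of the resulting disubstituted malonic acid in a non-acidic medium, which leaves the trisubstituted alkenes untouched.

Step 7
Reactants: 11 5-methyl-2-(3-methylbut-2-en-1-yl)hex-4-enoic acid
Product: 13 5-methyl-2-(3-methylbut-2-en-1-yl)hexa-1,4-dien-1-one (diprenylketene), via acid chloride 12 (not isolated)
Conditions: (COCl)2, DMF (cat.), CH2Cl2, 0 °C; concentrate; Et3N, Et2O, reflux; filter, distil under reduced pressure
Reagents that add atoms: oxalyl chloride, O=C(Cl)C(=O)Cl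
Why: Acid chloride formation followed by amine-induced 1,2-elimination of HCl is the standard entry to disubstituted ketenes, and the hindered dialkylketene should survive filtration and distillation before it dimerises.

Step 8
Reactants: 7 2-methyl-1-[5-(3-methylbut-2-en-1-yl)-2,4-bis(trimethylsilyloxy)furan-3-yl]propan-1-one; 13 diprenylketene
Product: 15 (6S)-5,6-dihydroxy-4-(2-methylpropanoyl)-2,2,6-tris(3-methylbut-2-en-1-yl)cyclohex-4-ene-1,3-dione, via bis-silylated annulation product 14 (not isolated)
Conditions: 13 (1.3 equiv, slow addition), O-allyl-N-(9-anthracenylmethyl)cinchonidinium or -cinchoninium phenoxide (10 mol%, whichever leads to the 6S product), toluene/CH2Cl2, −78 to −40 °C; then 1 M HCl, THF, 0 °C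
Reagents that add atoms: none
Why: Proposed new method: the ammonium phenoxide removes the 2-O-silyl group of 7 to give a chiral ammonium furan-2-olate whose furan C5 (furan C3 is blocked by the acyl group) adds to the central carbon of 13 (product bond C6–C1); the ketone enolate so formed attacks the lactone carbonyl (product bond C2–C3) to give a 7-oxabicyclo[2.2.1]heptene alkoxide that collapses by cleavage of the former ring C–O bond, and the released tertiary alkoxide takes a silyl group from the next molecule of 7 to carry the chain. The closest known reaction types are the Hauser–Kraus anionic annulation of lactone anions, Diels–Alder reactions of 2-silyloxyfurans followed by opening of the oxygen bridge, and vinylogous Mukaiyama reactions of 2-silyloxyfurans under chiral quaternary ammonium phenoxide catalysis, none of which has used a ketene as the two-carbon partner. The six-membered carbocycle closes in a 6-(enolendo)-exo-trig mode, formally a [4+2] cycloaddition of the furan diene across the ketene C=C. The only stereocentre, C6, is created in the first C–C bond formation under control of the cinchona cation, which is ion-paired at the furanolate oxygen next to the ring oxygen and should shield one face of furan C5; being quaternary, C6 cannot epimerise afterwards. The step needs C-acylation over O-acylation and closure onto the lactone carbonyl instead of the 3-acyl carbonyl; O-acylation and the aldol mode are reversible under the anionic conditions, whereas collapse of the bridge followed by O-silylation is not. Dilute acid then cleaves both silyl ethers to release 15.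

Compound list
1 | methyl oxirane-2-carboxylate (racemic) | COC(=O)C1CO1 | starting material
2 | (2-methylprop-1-en-1-yl)magnesium bromide | CC(C)=C[Mg]Br | starting material
3 | methyl 2-hydroxy-5-methylhex-4-enoate (racemic) | COC(=O)C(O)CC=C(C)C | intermediate
4 | methyl 4-methyl-3-oxopentanoate | COC(=O)CC(=O)C(C)C | starting material
5 | methyl 5-methyl-2-[(4-methyl-3-oxopentanoyl)oxy]hex-4-enoate (racemic) | COC(=O)C(CC=C(C)C)OC(=O)CC(=O)C(C)C | intermediate
6 | 4-hydroxy-5-(3-methylbut-2-en-1-yl)-3-(2-methylpropanoyl)furan-2(5H)-one (racemic) | CC(C)C(=O)C1=C(O)C(CC=C(C)C)OC1=O | intermediate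
7 | 2-methyl-1-[5-(3-methylbut-2-en-1-yl)-2,4-bis(trimethylsilyloxy)furan-3-yl]propan-1-one | CC(C)C(=O)c1c(O[Si](C)(C)C)oc(CC=C(C)C)c1O[Si](C)(C)C | intermediate
8 | 2,2-dimethyl-1,3-dioxane-4,6-dione | CC1(C)OC(=O)CC(=O)O1 | starting material
9 | 1-bromo-3-methylbut-2-ene | CC(C)=CCBr | starting material
10 | 2,2-dimethyl-5,5-bis(3-methylbut-2-en-1-yl)-1,3-dioxane-4,6-dione | CC1(C)OC(=O)C(CC=C(C)C)(CC=C(C)C)C(=O)O1 | intermediate
11 | 5-methyl-2-(3-methylbut-2-en-1-yl)hex-4-enoic acid | CC(C)=CCC(CC=C(C)C)C(=O)O | intermediate
12 | 5-methyl-2-(3-methylbut-2-en-1-yl)hex-4-enoyl chloride | CC(C)=CCC(CC=C(C)C)C(=O)Cl | intermediate (not isolated)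
13 | 5-methyl-2-(3-methylbut-2-en-1-yl)hexa-1,4-dien-1-one | CC(C)=CCC(CC=C(C)C)=C=O | intermediate
14 | (6S)-4-(2-methylpropanoyl)-2,2,6-tris(3-methylbut-2-en-1-yl)-5,6-bis(trimethylsilyloxy)cyclohex-4-ene-1,3-dione | CC(C)=CCC1(CC=C(C)C)C(=O)C(C(=O)C(C)C)=C(O[Si](C)(C)C)[C@@](O[Si](C)(C)C)(CC=C(C)C)C1=O | intermediate (not isolated)
15 | (6S)-5,6-dihydroxy-4-(2-methylpropanoyl)-2,2,6-tris(3-methylbut-2-en-1-yl)cyclohex-4-ene-1,3-dione | CC(C)=CCC1(CC=C(C)C)C(=O)C(C(=O)C(C)C)=C(O)[C@@](O)(CC=C(C)C)C1=O | target

Total step count: 8. Longest linear sequence: 5 steps (steps 1, 2, 3, 4 and 8); the ketene arm (steps 5, 6, 7) joins at step 8.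

Steps most likely to fail

Step 8. Several processes may divert the cascade: silyl capture of the ketone enolate before it closes the ring, closure onto the 3-acyl carbonyl instead of the lactone carbonyl, nucleophile-induced dimerisation of the ketene, or poor facial discrimination within the ion pair. The fallback gives up the annulation and takes the ring from an arene by known chemistry; it sets out from 9 and comes back at 15. Commercial 2-methyl-1-(2,4,6-trihydroxyphenyl)propan-1-one F1 would be C-alkylated three times with 9 (NaOMe, MeOH, 0 °C), the classical dearomatising polyprenylation of acylphloroglucinols, to give 3,5-dihydroxy-2-(2-methylpropanoyl)-4,6,6-tris(3-methylbut-2-en-1-yl)cyclohexa-2,4-dien-1-one (colupulone) F2. Its sodium dienolate (NaHMDS, THF, −78 °C) would then be hydroxylated at the enol carbon that bears the single prenyl group with an enantiopure (camphorsulfonyl)oxaziridine, the antipode being chosen for the (6S) product, to give 15.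

Step 4. Enolisation at C5 may stay incomplete, or the silyl enol ethers may hydrolyse during isolation. The fallback replaces silyl group transfer by a preformed metal dienolate; it sets out from 6 and comes back at 15. Compound 6 would be deprotonated twice with KHMDS (2.05 equiv, THF, −78 °C) to dipotassium 3-(2-methylpropanoyl)-5-(3-methylbut-2-en-1-yl)furan-2,4-diolate F3. After addition of one equivalent of O-allyl-N-(9-anthracenylmethyl)cinchonidinium or -cinchoninium bromide (the pseudoenantiomer that delivers the 6S product) in toluene, so that the reacting ion pair is again the chiral ammonium furanolate, 13 would be added. The annulated dipotassium salt of 15 F4 would be acidified with 1 M HCl to give 15 directly.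

Step 7. Dehydrochlorination of the α-branched acid chloride may be slow, so that the ketene dimerises or HCl adds to the prenyl double bonds. The fallback sets out from 10 and comes back at 13: flash vacuum pyrolysis of 10 (about 450 °C, low pressure, cold trap) would extrude acetone and carbon dioxide and deliver 13 without any acid chloride or amine salt; it makes no new compound.

Further compounds
F1 | step 8 | 2-methyl-1-(2,4,6-trihydroxyphenyl)propan-1-one | CC(C)C(=O)c1c(O)cc(O)cc1O
F2 | step 8 | 3,5-dihydroxy-2-(2-methylpropanoyl)-4,6,6-tris(3-methylbut-2-en-1-yl)cyclohexa-2,4-dien-1-one (colupulone) | CC(C)C(=O)C1=C(O)C(CC=C(C)C)=C(O)C(CC=C(C)C)(CC=C(C)C)C1=O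
F3 | step 4 | dipotassium 3-(2-methylpropanoyl)-5-(3-methylbut-2-en-1-yl)furan-2,4-diolate | CC(C)C(=O)c1c([O-])oc(CC=C(C)C)c1[O-].[K+].[K+]
F4 | step 4 | dipotassium salt of 15 (C5 enolate, C6 alkoxide) | CC(C)=CCC1(CC=C(C)C)C(=O)C(C(=O)C(C)C)=C([O-])[C@@]([O-])(CC=C(C)C)C1=O.[K+].[K+]
F0 | step 7 | none | none
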